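**Strategy.** The cyclohexane is cut at the bond between its ring CH2 and the quaternary carbon bearing methyl and vinyl. Since the other neighbour of that CH2 carries oxygen, the ring is the retron of a Lewis-acid 1,3 O-to-C shift (Ferrier/Petasis–Ferrier type): a 2-methylidene-6-methyl-6-vinyloxane ionises at its tertiary allylic C–O bond and the aluminium enolate closes the carbocycle through its terminal carbon, giving ring, quaternary stereocentre and ketone in one operation. The oxane arises from an alkynol built by two Barbier allylations; D-glyceraldehyde acetonide is a traceless source of absolute configuration.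

Key step: step 14

Remark on the chemistry: the tertiary carbinol carbon made in step 3 (later the quaternary ring carbon) is expected as an epimer mixture and is drawn without configuration in 7–11 and 19–22; it becomes planar in step 14.

Step 1
Reactants: 1 (4R)-2,2-dimethyl-1,3-dioxolane-4-carbaldehyde; 2 methyl acrylate
Product: 3 methyl 2-{[(4R)-2,2-dimethyl-1,3-dioxolan-4-yl](hydroxy)methyl}prop-2-enoate (both carbinol epimers)
Conditions: DABCO (0.5 equiv), 1,4-dioxane/H2O 1:1, rt
Reagents that add atoms: none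
Why: Baylis–Hillman reaction of an α-alkoxy aldehyde with an acrylate; the carbinol configuration is irrelevant because it is erased in step 2.

Step 2
Reactants: 3
Product: 4 methyl (2Z)-2-(bromomethyl)-3-[(4S)-2,2-dimethyl-1,3-dioxolan-4-yl]prop-2-enoate
Conditions: NBS, Me2S, CH2Cl2, 0 °C to rt
Reagents that add atoms: N-bromosuccinimide, O=C1CCC(=O)N1Br
Why: Corey–Kim-type activation of the allylic alcohol followed by SN2′ delivery of bromide should give the more stable (Z)-2-(bromomethyl)alkenoate under non-acidic conditions that spare the acetonide.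

Step 3
Reactants: 4; 5 but-3-en-2-one
Product: 8 (4R,5RS)-4-[(4S)-2,2-dimethyl-1,3-dioxolan-4-yl]-5-ethenyl-5-methyl-3-methylideneoxolan-2-one, via allylzinc bromide 6 (not isolated), via bromozinc alkoxide 7 (not isolated)
Conditions: activated Zn dust, THF, 45 °C; aq. NH4Cl
Reagents that add atoms: none
Why: Barbier allylation with lactonisation (Dreiding–Schmidt reaction): the γ-carbon of the allylzinc adds 1,2 to the ketone through a six-membered transition state, and C-4 is set by the dioxolane stereocentre, whose C–H eclipses the alkene to relieve allylic strain with the Z-CH2Zn group so that the ketone enters anti to the dioxolane C–C bond with the oxygen outside; a minor C-4 epimer would be a separable diastereomer.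

Step 4
Reactants: 8
Product: 9 (3R,4RS)-3-[(4S)-2,2-dimethyl-1,3-dioxolan-4-yl]-4-methyl-2-methylidenehex-5-ene-1,4-diol
Conditions: i-Bu2AlH (4.5 equiv), CH2Cl2, −78 to 0 °C; aq. KNaC4H4O6
Reagents that add atoms: none
Why: 1,2-selective hydride reduction of the α-methylidene lactone through its lactol should give the primary allylic alcohol and free the tertiary hydroxyl without touching the acetonide.

Step 5
Reactants: 9
Product: 10 (3RS,4R)-6-[(tert-butyldimethylsilyl)oxy]-4-[(4S)-2,2-dimethyl-1,3-dioxolan-4-yl]-3-methyl-5-methylidenehex-1-en-3-ol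
Conditions: TBSCl, imidazole, CH2Cl2, 0 °C
Reagents that add atoms: tert-butyldimethylsilyl chloride, CC(C)(C)[Si](C)(C)Cl
Why: silylation discriminates the primary allylic hydroxyl from the hindered tertiary one.

Step 6
Reactants: 10
Product: 11 (2S,3RS)-2-{3-[(tert-butyldimethylsilyl)oxy]prop-1-en-2-yl}-3-hydroxy-3-methylpent-4-enal
Conditions: H5IO6 (1.5 equiv), EtOAc, 0 °C to rt
Reagents that add atoms: none
Why: one-pot acetonide hydrolysis and Malaprade glycol cleavage should release the aldehyde and remove the controlling dioxolane stereocentre; the epimerisable β,γ-unsaturated aldehyde is used crude.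

Step 7
Reactants: 12 prop-2-enoyl chloride; 13 2-(trimethylsilyl)ethanol
Product: 14 2-(trimethylsilyl)ethyl prop-2-enoate
Conditions: Et3N, CH2Cl2, 0 °C
Reagents that add atoms: none
Why: simple acylation of a primary alcohol by an acid chloride gives the fluoride-cleavable acrylate.

Step 8
Reactants: 14; 15 3-(trimethylsilyl)prop-2-ynal
Product: 16 2-(trimethylsilyl)ethyl 3-hydroxy-2-methylidene-5-(trimethylsilyl)pent-4-ynoate (racemic)
Conditions: DABCO (0.2 equiv), THF, rt
Reagents that add atoms: none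
Why: Baylis–Hillman reaction of a reactive ynal; the carbinol centre is erased in step 9.

Step 9
Reactants: 16
Product: 17 2-(trimethylsilyl)ethyl (2Z)-2-(bromomethyl)-5-(trimethylsilyl)pent-2-en-4-ynoate
Conditions: NBS, Me2S, CH2Cl2, 0 °C to rt
Reagents that add atoms: N-bromosuccinimide, O=C1CCC(=O)N1Br
Why: the same Corey–Kim-type SN2′ bromination as in step 2 should give the conjugated (Z)-enynoate allyl bromide, the silyl group blocking the alkyne terminus.

Step 10
Reactants: 11; 17
Product: 19 2-(trimethylsilyl)ethyl (3R,4R,5R,6RS)-5-{3-[(tert-butyldimethylsilyl)oxy]prop-1-en-2-yl}-4,6-dihydroxy-6-methyl-2-methylidene-3-[(trimethylsilyl)ethynyl]oct-7-enoate, via allylindium bromide 18 (not isolated)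
Conditions: In powder (1.5 equiv), THF/H2O 1:1, rt
Reagents that add atoms: none
Why: aqueous indium Barbier allylation through the γ-carbon in a chair transition state, in which the (Z)-reagent gives the syn C-3/C-4 pair and the aldehyde face is fixed by chelation of indium between the carbonyl and the free tertiary β-hydroxyl (attack anti to the C-5 substituent); the bulky ester should retard lactonisation.

Step 11
Reactants: 19
Product: 20 2-(trimethylsilyl)ethyl (3R,4R,5R,6RS)-5-{3-[(tert-butyldimethylsilyl)oxy]prop-1-en-2-yl}-6-hydroxy-6-methyl-2-methylidene-4-[(triethylsilyl)oxy]-3-[(trimethylsilyl)ethynyl]oct-7-enoate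
Conditions: TESCl, imidazole, DMF, 0 °C
Reagents that add atoms: triethylsilyl chloride, CC[Si](CC)(CC)Cl
Why: the secondary hydroxyl is silylated in preference to the tertiary one, which prevents its own 5-endo addition to the alkyne in step 13 and its lactonisation.

Step 12
Reactants: 20
Product: 21 2-(trimethylsilyl)ethyl (3S,4R,5R,6RS)-5-{3-[(tert-butyldimethylsilyl)oxy]prop-1-en-2-yl}-3-ethynyl-6-hydroxy-6-methyl-2-methylidene-4-[(triethylsilyl)oxy]oct-7-enoate
Conditions: K2CO3 (0.3 equiv), MeOH, 0 °C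
Reagents that add atoms: none
Why: mild methanolysis cleaves only the alkynyl C–Si bond, while silyl ethers and the hindered ester should survive.

Step 13
Reactants: 21
Product: 22 2-(trimethylsilyl)ethyl 2-[(3S,4R,5R,6RS)-5-{3-[(tert-butyldimethylsilyl)oxy]prop-1-en-2-yl}-6-ethenyl-6-methyl-2-methylidene-4-[(triethylsilyl)oxy]oxan-3-yl]prop-2-enoate
Conditions: AuCl (5 mol %), K2CO3 (10 mol %), MeCN, rt; filtration through basic alumina
Reagents that add atoms: none
Why: base-buffered gold-catalysed 6-exo-dig hydroalkoxylation of the terminal alkyne by the tertiary hydroxyl should give the exocyclic enol ether, which is an allyl vinyl ether and is used without further purification.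

Step 14
Reactants: 22
Product: 24 2-(trimethylsilyl)ethyl 2-[(1S,2S,3R,4S)-3-{3-[(tert-butyldimethylsilyl)oxy]prop-1-en-2-yl}-4-ethenyl-2-hydroxy-4-methyl-6-oxocyclohexyl]prop-2-enoate, via triethylsilyl ether ketone 23 (not isolated)
Conditions: Me2AlCl (1.5 equiv), CH2Cl2, −78 to −40 °C; aq. KNaC4H4O6; crude with PPTS (0.2 equiv), MeOH, 0 °C
Reagents that add atoms: none
Why: Proposed new method: Me2AlCl binds the ring oxygen, the tertiary allylic C–O bond ionises to a contact ion pair of an aluminium enolate and a methyl-substituted allyl cation, and the terminal enolate carbon bonds to the substituted allyl terminus so that the former ring oxygen becomes the ketone oxygen (the PPTS stage then only removes the triethylsilyl group). The closest known reaction type is the Lewis-acid 1,3 O-to-C rearrangement of allyl vinyl ethers and its ring-contracting Ferrier and Petasis–Ferrier relatives, asked here to override the 3,3 (Claisen) ring expansion known for 2-methylidene-6-vinyloxanes. The carbocycle closes in a 6-(enolendo)-exo-trig mode. The new quaternary centre C-4 is set by the adjacent C-3: in a chair transition state with the two alkenyl substituents equatorial and the silyloxy group axial, the C-3 hydrogen eclipses the allyl unit to minimise allylic strain, so vinyl becomes equatorial and methyl axial, cis to the C-3 substituent, and both carbinol epimers of 22 converge on the same planar cation. The step needs 1,3 over 3,3 recombination, which dissociative low-temperature conditions and six- versus eight-membered closure should secure, and reaction at the terminal enolate carbon, which the exocyclic enol ether guarantees.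

Step 15
Reactants: 24
Product: 25 2-(trimethylsilyl)ethyl 2-[(1R,2S,3R,4S,6S)-3-{3-[(tert-butyldimethylsilyl)oxy]prop-1-en-2-yl}-4-ethenyl-2,6-dihydroxy-4-methylcyclohexyl]prop-2-enoate
Conditions: Me4NBH(OAc)3 (5 equiv), MeCN/AcOH 1:1, −30 to −20 °C
Reagents that add atoms: none
Why: Evans–Saksena reduction, in which the axial C-2 hydroxyl binds boron and delivers hydride to the same face of the ketone, should give the anti-1,3-diol with the new C-6 hydroxyl equatorial, while the enoate is inert.

Step 16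
Reactants: 26 3-methylfuran-2(5H)-one
Product: 29 (2Z)-4-(acetyloxy)-2-methylbut-2-enoic acid, via lithium hydroxy carboxylate 27 (not isolated), via dilithium alkoxide carboxylate 28 (not isolated)
Conditions: LiOH·H2O (1.0 equiv), THF/H2O, 0 °C; evaporate, dry; LiN(SiMe3)2 (1.05 equiv), THF, −78 °C; AcCl (1.0 equiv), −78 °C; 1 M HCl to pH 3
Reagents that add atoms: lithium hydroxide, [Li+].[OH-]; acetyl chloride, CC(=O)Cl
Why: saponification of the butenolide fixes the Z geometry, and the alkoxide of the dianion is acetylated far faster than the carboxylate, so relactonisation through a mixed anhydride should be avoided.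

Step 17
Reactants: 25; 29
Product: 31 2-(trimethylsilyl)ethyl 2-[(1S,2S,3R,4S,6S)-6-{[(2Z)-4-(acetyloxy)-2-methylbut-2-enoyl]oxy}-3-{3-[(tert-butyldimethylsilyl)oxy]prop-1-en-2-yl}-4-ethenyl-2-hydroxy-4-methylcyclohexyl]prop-2-enoate, via mixed anhydride 30 (not isolated)
Conditions: 2,4,6-Cl3C6H2COCl, Et3N, THF, 0 °C; then 25, DMAP, toluene, 0 °C to rt
Reagents that add atoms: none
Why: Yamaguchi esterification, which is known to keep Z-2-methylbut-2-enoates from isomerising, should acylate the equatorial C-6 hydroxyl rather than the axial C-2 hydroxyl, which is flanked by two branched carbons and 1,3-diaxial to the ring methyl.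

Step 18
Reactants: 31
Product: 32 2-[(1S,2S,3R,4S,6S)-6-{[(2Z)-4-(acetyloxy)-2-methylbut-2-enoyl]oxy}-4-ethenyl-2-hydroxy-3-(3-hydroxyprop-1-en-2-yl)-4-methylcyclohexyl]prop-2-enoic acid
Conditions: Bu4NF (4 equiv), AcOH (4 equiv), THF, 0 °C to rt; pH 4 NaH2PO4 buffer
Reagents that add atoms: none
Why: buffered fluoride removes the silyl ether and fragments the 2-(trimethylsilyl)ethyl ester to the carboxylate, sparing the acetate and the enoate ester, and the mild acidification should avoid lactonisation of the hydroxy acid.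

**Compound list**

1 | (4R)-2,2-dimethyl-1,3-dioxolane-4-carbaldehyde | O=C[C@H]1COC(C)(C)O1 | starting material
2 | methyl acrylate | C=CC(=O)OC | starting material
3 | methyl 2-{[(4R)-2,2-dimethyl-1,3-dioxolan-4-yl](hydroxy)methyl}prop-2-enoate | C=C(C(O)[C@H]1COC(C)(C)O1)C(=O)OC | intermediate
4 | methyl (2Z)-2-(bromomethyl)-3-[(4S)-2,2-dimethyl-1,3-dioxolan-4-yl]prop-2-enoate | COC(=O)/C(CBr)=C/[C@H]1COC(C)(C)O1 | intermediate
5 | but-3-en-2-one | CC(=O)C=C | starting material
6 | methyl (2Z)-2-[(bromozincio)methyl]-3-[(4S)-2,2-dimethyl-1,3-dioxolan-4-yl]prop-2-enoate | COC(=O)/C(C[Zn]Br)=C/[C@H]1COC(C)(C)O1 | intermediate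
7 | bromozinc (3RS,4R)-4-[(4S)-2,2-dimethyl-1,3-dioxolan-4-yl]-5-(methoxycarbonyl)-3-methylhexa-1,5-dien-3-olate | C=C(C(=O)OC)[C@H]([C@H]1COC(C)(C)O1)C(C)(O[Zn]Br)C=C | intermediate
8 | (4R,5RS)-4-[(4S)-2,2-dimethyl-1,3-dioxolan-4-yl]-5-ethenyl-5-methyl-3-methylideneoxolan-2-one | C=C1C(=O)OC(C)(C=C)[C@H]1[C@H]2COC(C)(C)O2 | intermediate
9 | (3R,4RS)-3-[(4S)-2,2-dimethyl-1,3-dioxolan-4-yl]-4-methyl-2-methylidenehex-5-ene-1,4-diol | C=C(CO)[C@H]([C@H]1COC(C)(C)O1)C(C)(O)C=C | intermediate
10 | (3RS,4R)-6-[(tert-butyldimethylsilyl)oxy]-4-[(4S)-2,2-dimethyl-1,3-dioxolan-4-yl]-3-methyl-5-methylidenehex-1-en-3-ol | C=C(CO[Si](C)(C)C(C)(C)C)[C@H]([C@H]1COC(C)(C)O1)C(C)(O)C=C | intermediate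
11 | (2S,3RS)-2-{3-[(tert-butyldimethylsilyl)oxy]prop-1-en-2-yl}-3-hydroxy-3-methylpent-4-enal | C=C(CO[Si](C)(C)C(C)(C)C)[C@H](C=O)C(C)(O)C=C | intermediate
12 | prop-2-enoyl chloride | C=CC(=O)Cl | starting material
13 | 2-(trimethylsilyl)ethanol | C[Si](C)(C)CCO | starting material
14 | 2-(trimethylsilyl)ethyl prop-2-enoate | C=CC(=O)OCC[Si](C)(C)C | intermediate
15 | 3-(trimethylsilyl)prop-2-ynal | C[Si](C)(C)C#CC=O | starting material
16 | 2-(trimethylsilyl)ethyl 3-hydroxy-2-methylidene-5-(trimethylsilyl)pent-4-ynoate | C=C(C(O)C#C[Si](C)(C)C)C(=O)OCC[Si](C)(C)C | intermediate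
17 | 2-(trimethylsilyl)ethyl (2Z)-2-(bromomethyl)-5-(trimethylsilyl)pent-2-en-4-ynoate | C[Si](C)(C)C#C/C=C(\CBr)C(=O)OCC[Si](C)(C)C | intermediate
18 | allylindium species from 17, drawn as 2-(trimethylsilyl)ethyl (2Z)-2-[(dibromoindiganyl)methyl]-5-(trimethylsilyl)pent-2-en-4-ynoate | C[Si](C)(C)C#C/C=C(\C[In](Br)Br)C(=O)OCC[Si](C)(C)C | intermediate
19 | 2-(trimethylsilyl)ethyl (3R,4R,5R,6RS)-5-{3-[(tert-butyldimethylsilyl)oxy]prop-1-en-2-yl}-4,6-dihydroxy-6-methyl-2-methylidene-3-[(trimethylsilyl)ethynyl]oct-7-enoate | C=CC(C)(O)[C@H](C(=C)CO[Si](C)(C)C(C)(C)C)[C@H](O)[C@@H](C#C[Si](C)(C)C)C(=C)C(=O)OCC[Si](C)(C)C | intermediate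
20 | 2-(trimethylsilyl)ethyl (3R,4R,5R,6RS)-5-{3-[(tert-butyldimethylsilyl)oxy]prop-1-en-2-yl}-6-hydroxy-6-methyl-2-methylidene-4-[(triethylsilyl)oxy]-3-[(trimethylsilyl)ethynyl]oct-7-enoate | C=CC(C)(O)[C@H](C(=C)CO[Si](C)(C)C(C)(C)C)[C@H](O[Si](CC)(CC)CC)[C@@H](C#C[Si](C)(C)C)C(=C)C(=O)OCC[Si](C)(C)C | intermediate
21 | 2-(trimethylsilyl)ethyl (3S,4R,5R,6RS)-5-{3-[(tert-butyldimethylsilyl)oxy]prop-1-en-2-yl}-3-ethynyl-6-hydroxy-6-methyl-2-methylidene-4-[(triethylsilyl)oxy]oct-7-enoate | C=CC(C)(O)[C@H](C(=C)CO[Si](C)(C)C(C)(C)C)[C@H](O[Si](CC)(CC)CC)[C@@H](C#C)C(=C)C(=O)OCC[Si](C)(C)C | intermediate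
22 | 2-(trimethylsilyl)ethyl 2-[(3S,4R,5R,6RS)-5-{3-[(tert-butyldimethylsilyl)oxy]prop-1-en-2-yl}-6-ethenyl-6-methyl-2-methylidene-4-[(triethylsilyl)oxy]oxan-3-yl]prop-2-enoate | C=C1OC(C)(C=C)[C@H](C(=C)CO[Si](C)(C)C(C)(C)C)[C@H](O[Si](CC)(CC)CC)[C@@H]1C(=C)C(=O)OCC[Si](C)(C)C | intermediate
23 | 2-(trimethylsilyl)ethyl 2-[(1S,2S,3R,4S)-3-{3-[(tert-butyldimethylsilyl)oxy]prop-1-en-2-yl}-4-ethenyl-4-methyl-6-oxo-2-[(triethylsilyl)oxy]cyclohexyl]prop-2-enoate | C=C[C@]1(C)CC(=O)[C@@H](C(=C)C(=O)OCC[Si](C)(C)C)[C@@H](O[Si](CC)(CC)CC)[C@H]1C(=C)CO[Si](C)(C)C(C)(C)C | intermediate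
24 | 2-(trimethylsilyl)ethyl 2-[(1S,2S,3R,4S)-3-{3-[(tert-butyldimethylsilyl)oxy]prop-1-en-2-yl}-4-ethenyl-2-hydroxy-4-methyl-6-oxocyclohexyl]prop-2-enoate | C=C[C@]1(C)CC(=O)[C@@H](C(=C)C(=O)OCC[Si](C)(C)C)[C@@H](O)[C@H]1C(=C)CO[Si](C)(C)C(C)(C)C | intermediate
25 | 2-(trimethylsilyl)ethyl 2-[(1R,2S,3R,4S,6S)-3-{3-[(tert-butyldimethylsilyl)oxy]prop-1-en-2-yl}-4-ethenyl-2,6-dihydroxy-4-methylcyclohexyl]prop-2-enoate | C=C[C@]1(C)C[C@H](O)[C@@H](C(=C)C(=O)OCC[Si](C)(C)C)[C@@H](O)[C@H]1C(=C)CO[Si](C)(C)C(C)(C)C | intermediate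
26 | 3-methylfuran-2(5H)-one | CC1=CCOC1=O | starting material
27 | lithium (2Z)-4-hydroxy-2-methylbut-2-enoate | [Li+].[O-]C(=O)/C(C)=C\CO | intermediate
28 | dilithium (2Z)-2-methyl-4-oxidobut-2-enoate | [Li+].[Li+].[O-]C(=O)/C(C)=C\C[O-] | intermediate
29 | (2Z)-4-(acetyloxy)-2-methylbut-2-enoic acid | OC(=O)/C(C)=C\COC(C)=O | intermediate
30 | (2Z)-4-(acetyloxy)-2-methylbut-2-enoic 2,4,6-trichlorobenzoic anhydride | O=C(OC(=O)c1c(Cl)cc(Cl)cc1Cl)/C(C)=C\COC(C)=O | intermediate
31 | 2-(trimethylsilyl)ethyl 2-[(1S,2S,3R,4S,6S)-6-{[(2Z)-4-(acetyloxy)-2-methylbut-2-enoyl]oxy}-3-{3-[(tert-butyldimethylsilyl)oxy]prop-1-en-2-yl}-4-ethenyl-2-hydroxy-4-methylcyclohexyl]prop-2-enoate | C=C[C@]1(C)C[C@H](OC(=O)/C(C)=C\COC(C)=O)[C@@H](C(=C)C(=O)OCC[Si](C)(C)C)[C@@H](O)[C@H]1C(=C)CO[Si](C)(C)C(C)(C)C | intermediate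
32 | 2-[(1S,2S,3R,4S,6S)-6-{[(2Z)-4-(acetyloxy)-2-methylbut-2-enoyl]oxy}-4-ethenyl-2-hydroxy-3-(3-hydroxyprop-1-en-2-yl)-4-methylcyclohexyl]prop-2-enoic acid | C=C[C@]1(C)C[C@H](OC(=O)/C(C)=C\COC(C)=O)[C@@H](C(=C)C(=O)O)[C@@H](O)[C@H]1C(=C)CO | target

**Step count and risks**

Total step count: 18. Longest linear sequence: 14 steps (steps 1–6, 10–15, 17 and 18).

Steps most likely to fail:

1. Step 14 (Proposed new method). The ion pair may recombine in the 3,3 sense to an eight-membered ketone, the allyl cation may be captured by the neighbouring 1,1-disubstituted alkene, or the two faces of the cation may be poorly discriminated. The fallback uses known chemistry, sets out from 21 and returns at 23. The tertiary hydroxyl of 21 would be converted with LiN(SiMe3)2 and ClCO2Me into the tertiary allylic methyl carbonate F1. The terminal alkyne of F1 would be hydrated with catalytic Hg(OTf)2 in wet MeCN to the methyl ketone F2. F2 would then be cyclised by an intramolecular Tsuji–Trost alkylation (LiN(SiMe3)2, THF, −78 °C, then Pd(PPh3)4): the kinetic methyl enolate attacks the substituted terminus of the π-allylpalladium unit, the only mode that closes a six-membered ring, and the face-equilibrating allyl complex makes the closure stereoconvergent. This gives 23, which PPTS in MeOH converts into 24.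

2. Step 10. The syn relationship may be lost by E/Z equilibration of the allylindium species, the reagent may react through its alkyne terminus, or chelation control of the aldehyde face may be weak. The fallback sets out from 16 and returns at 19. Acetylation of 16 (Ac2O, DMAP) would give the Baylis–Hillman acetate F3. Borylation of F3 with B2pin2 and catalytic Pd2(dba)3 would give the geometrically fixed (Z)-allylboronate F4. Thermal allylboration of 11 with F4 in toluene proceeds through a closed chair transition state that transfers the alkene geometry and cannot involve the alkyne terminus, giving 19.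

3. Step 17. Site selectivity between the two secondary hydroxyls may be lost, or the free ring hydroxyl may lactonise onto the acrylate ester under DMAP. The fallback sets out from 23 (isolated by omitting the PPTS stage of step 14) and returns at 32. Luche reduction of 23 (NaBH4, CeCl3, MeOH, −40 °C) should deliver hydride from the face opposite the syn-axial methyl and silyloxy groups and give the axial alcohol F5, the only free hydroxyl. Mitsunobu esterification of F5 with 29 (PPh3, DIAD, toluene) inverts this centre and gives the triply silylated ester F6. Bu4NF with AcOH then removes all three silyl groups from F6 to give 32.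

**Further compounds**

F1 | step 14 | 2-(trimethylsilyl)ethyl (3S,4R,5R,6RS)-5-{3-[(tert-butyldimethylsilyl)oxy]prop-1-en-2-yl}-3-ethynyl-6-[(methoxycarbonyl)oxy]-6-methyl-2-methylidene-4-[(triethylsilyl)oxy]oct-7-enoate | C=CC(C)(OC(=O)OC)[C@H](C(=C)CO[Si](C)(C)C(C)(C)C)[C@H](O[Si](CC)(CC)CC)[C@@H](C#C)C(=C)C(=O)OCC[Si](C)(C)C
F2 | step 14 | 3-acetyl analogue of F1 (methyl ketone in place of the ethynyl group, other centres as in 21) | C=CC(C)(OC(=O)OC)[C@H](C(=C)CO[Si](C)(C)C(C)(C)C)[C@H](O[Si](CC)(CC)CC)[C@@H](C(C)=O)C(=C)C(=O)OCC[Si](C)(C)C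
F3 | step 10 | 2-(trimethylsilyl)ethyl 3-(acetyloxy)-2-methylidene-5-(trimethylsilyl)pent-4-ynoate | C=C(C(OC(C)=O)C#C[Si](C)(C)C)C(=O)OCC[Si](C)(C)C
F4 | step 10 | 2-(trimethylsilyl)ethyl (2E)-2-[(4,4,5,5-tetramethyl-1,3,2-dioxaborolan-2-yl)methyl]-5-(trimethylsilyl)pent-2-en-4-ynoate | C[Si](C)(C)C#C/C=C(\CB1OC(C)(C)C(C)(C)O1)C(=O)OCC[Si](C)(C)C
F5 | step 17 | 2-(trimethylsilyl)ethyl 2-[3-{3-[(tert-butyldimethylsilyl)oxy]prop-1-en-2-yl}-4-ethenyl-6-hydroxy-4-methyl-2-[(triethylsilyl)oxy]cyclohexyl]prop-2-enoate, axial C-6 alcohol (C-6 epimer of the 2-O-triethylsilyl ether of 25) | C=C[C@]1(C)C[C@@H](O)[C@@H](C(=C)C(=O)OCC[Si](C)(C)C)[C@@H](O[Si](CC)(CC)CC)[C@H]1C(=C)CO[Si](C)(C)C(C)(C)C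
F6 | step 17 | 2-O-triethylsilyl ether of 31 | C=C[C@]1(C)C[C@H](OC(=O)/C(C)=C\COC(C)=O)[C@@H](C(=C)C(=O)OCC[Si](C)(C)C)[C@@H](O[Si](CC)(CC)CC)[C@H]1C(=C)CO[Si](C)(C)C(C)(C)C
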